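All runs are calculated with made-up constants.

This closed, stirred vessel holds two solids. D feeds X into solution and Q feeds J, and J then goes either with X into G or alone into Z.

| flask | D | Q | remark | time |
|---|---|---|---|---|
| Sunday's | 20 mM | 0.35 equiv | run made earlier |  |
| Wednesday's | 20 mM | 0.52 equiv | run made earlier |  |
| Friday's | 30 mM | 0.70 equiv | run made earlier |  |
| flask | 20 mM | 0.700 equiv |  | 2.5 min |

| run | time / min | G / % | X / % |
|---|---|---|---|
| Sunday's | 0.167 | 0.5 | 19.6 |
| Sunday's | 0.500 | 0.2 | 45.8 |
| Sunday's | 0.833 | 1.8 | 58.3 |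
| Sunday's | 1.33 | 3.7 | 67.5 |
| Sunday's | 2.00 | 4.8 | 73.2 |
| Sunday's | 2.50 | 3.9 | 74.1 |
| Wednesday's | 0.167 | 0.8 | 21.0 |
| Wednesday's | 0.500 | 1.4 | 45.5 |
| Wednesday's | 0.833 | 2.0 | 59.2 |
| Wednesday's | 1.33 | 5.0 | 67.4 |
| Wednesday's | 2.00 | 6.4 | 72.4 |
| Wednesday's | 2.50 | 5.7 | 73.8 |
| Friday's | 0.200 | 0 | 15.8 |
| Friday's | 0.417 | 0.3 | 28.1 |
| Friday's | 0.667 | 1.0 | 35.8 |
| Friday's | 1.33 | 3.2 | 44.7 |
| Friday's | 2.50 | 5.7 | 48.9 |

(scatter of a reading: 0.5 percentage points)

- solid, in amounts per volume of the solution: D, Q
- steps that have been proposed: D <-> X; X + J -> G; J -> Z; Q <-> J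
- at the start none of D is in solution
- at the start none of Q is in solution
- X means what is dissolved; the solid is not counted in it

- amount of G at 2.5 min, in percent of the D charged
- concentration of X in solution at 2.5 min, in percent of saturation

You need one number. By the end of Sunday's run [X] reads 14.8 mM, with 22.0% of its D still undissolved. Friday's larger charge reads 14.7 mM. So I take [X] as levelling just under saturation, and I expect the same in your flask.

But [X] climbs through Sunday's run, from 19.6% to 74.1% of the D charged, so the fate of J can shift along the way, and I count a whole-run average. Q is the limiting reagent, so count G per Q charged, once Q is spent. Sunday's last two readings give 0.124, and Wednesday's give 0.116. Their mean is s = 0.120, the whole-run share of J that ends as G rather than Z, its selectivity. Multiply s by the equivalents and your flask gets 8.42%.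

Is one number enough? It needs Q spent in time. Friday's G was still rising at 2.50 min, and its 1.71 mM divided by s puts the Q passed by then near 14.2 mM, as an estimate. That is barely more than your flask's charge of 14.0 mM, so the margin is thin, but I keep 8.42%.

The forecast gave 7.3%, below mine, and 96%, finding that G rises “less than proportionally with Q”.

The flask gives 8.46% of G, with X at 96.4% of saturation.

    D ⇌ X, rate k1*(cs1 - [X]) while solid is left; crystals form when [X] > cs1 (solubility = 15.0 mM, k = 0.0320 /s)
    X + J → G (k = 1.00 /M/s)
    J → Z (k = 0.0830 /s)
    Q ⇌ J, rate k4*(cs4 - [J]) while solid is left; crystals form when [J] > cs4 (solubility = 12.0 mM, k = 0.00860 /s)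

That is 0.121 of G per Q charged, and 5.2% of the charged Q is still there, solid or dissolved, at 2.50 min. Now take the neighbouring flask with 12 mM of D, at the same equivalents and time. There s again promises 8.42%, yet that flask holds 7.51%, or 0.107 per Q charged, with 0.035% of its Q left.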